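**Retrosynthetic overview**

1. Feature: ring C, the terminal 2-hydroxy-4-methoxy-6-methylbenzoyl ring, is an orsellinate. Its carbons C1–C6 and the 6-methyl are C2–C8 of a 3,5,7-trioxooctanoyl chain, and ring bond C1–C6 is chain bond C2–C7.
2. Target 18 ⇒ (O-methylation of ring C 4-OH) 4-O-demethyl tridepside 17 ⇒ (aldol C2→C7, dehydration, aromatisation) aryl 3,5,7-trioxooctanoate 15.
3. 15 ⇒ (chain ester C–O, acylketene trapping) ring B–ring A phenol 7 + diketo-dioxinone 13; 13 ⇒ two Claisen acylations of dioxinone 8.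
4. 7 ⇒ (depside ester, then O-debenzylation) acid 4 + methyl orsellinate 1; 4 ⇒ 1 by O-benzylation, O-methylation and saponification.
5. Ring order: rings A and B come intact from methyl orsellinate; ring C is the only ring built, in step 9.

Key step: step 9

Remark: the target has no stereocentre and no configurationally stable axis, so it is achiral and no step needs stereocontrol.

**Route**

Step 1
Reactants: 1 methyl orsellinate (methyl 2,4-dihydroxy-6-methylbenzoate)
Product: 2 methyl 4-(benzyloxy)-2-hydroxy-6-methylbenzoate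
Conditions: BnBr (1.05 equiv), K2CO3, acetone, reflux
Reagents that add atoms: benzyl bromide, BrCc1ccccc1
Why: Williamson ether synthesis; the 4-OH is the free, more acidic phenol while the 2-OH is hydrogen-bonded to the ester carbonyl, so one equivalent of halide should alkylate O-4 only.

Step 2
Reactants: 2 methyl 4-(benzyloxy)-2-hydroxy-6-methylbenzoate
Product: 3 methyl 4-(benzyloxy)-2-methoxy-6-methylbenzoate
Conditions: MeI (3 equiv), K2CO3, DMF, 60 °C
Reagents that add atoms: iodomethane, CI
Why: Williamson methylation of the hydrogen-bonded phenol, which needs excess halide and a dipolar solvent; no other acidic site is left.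

Step 3
Reactants: 3 methyl 4-(benzyloxy)-2-methoxy-6-methylbenzoate
Product: 4 4-(benzyloxy)-2-methoxy-6-methylbenzoic acid
Conditions: KOH, DMSO–H2O, 90 °C; then 1 M HCl, 0 °C
Reagents that add atoms: potassium hydroxide, [K+].[OH-]
Why: saponification of a di-ortho-substituted methyl benzoate is slow and so is run hot in aqueous DMSO; both ethers are inert to base and cold acidification should avoid decarboxylation.

Step 4
Reactants: 4 4-(benzyloxy)-2-methoxy-6-methylbenzoic acid; 1 methyl orsellinate
Product: 6 methyl 4-{[4-(benzyloxy)-2-methoxy-6-methylbenzoyl]oxy}-2-hydroxy-6-methylbenzoate, via mixed trifluoroacetic anhydride 5 (not isolated)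
Conditions: TFAA (2.5 equiv), PhMe, rt; aq NaHCO3
Reagents that add atoms: none
Why: TFAA-mediated depside esterification; the acylium-like mixed anhydride 5 suits a di-ortho-substituted acid and should acylate the free 4-OH of 1 rather than the hydrogen-bonded 2-OH, and any aryl trifluoroacetate is cleaved in the bicarbonate wash.

Step 5
Reactants: 6 methyl 4-{[4-(benzyloxy)-2-methoxy-6-methylbenzoyl]oxy}-2-hydroxy-6-methylbenzoate
Product: 7 methyl 2-hydroxy-4-[(4-hydroxy-2-methoxy-6-methylbenzoyl)oxy]-6-methylbenzoate (ring B–ring A phenol)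
Conditions: H2 (1 atm), 10% Pd/C, EtOAc, rt
Reagents that add atoms: none
Why: catalytic hydrogenolysis of the benzyl aryl ether; the aryl ester, the methyl ester and the arenes are not touched under these conditions.

Step 6
Reactants: 8 2,2,6-trimethyl-4H-1,3-dioxin-4-one
Product: 10 2,2-dimethyl-6-(2-oxopropyl)-4H-1,3-dioxin-4-one, via lithium dienolate 9 (not isolated)
Conditions: LiHMDS (2 equiv, with 2 equiv of 8), THF, −78 °C; AcCl (1 equiv); aq NH4Cl
Reagents that add atoms: acetyl chloride, CC(Cl)=O
Why: crossed Claisen condensation; the vinylogous enolate 9 is C-acylated at the exocyclic γ-carbon, and the second equivalent of 9 takes the proton of the more acidic product and returns 8 on quench.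

Step 7
Reactants: 10 2,2-dimethyl-6-(2-oxopropyl)-4H-1,3-dioxin-4-one
Product: 13 6-(2,4-dioxopentyl)-2,2-dimethyl-4H-1,3-dioxin-4-one, via dilithium dianion 11 (not isolated), via Weinreb tetrahedral adduct 12 (not isolated)
Conditions: LDA (2.2 equiv, commercial solution), THF, −78 °C; MeCON(OMe)Me, −78 to −20 °C; 1 M HCl, 0 °C
Reagents that add atoms: N-methoxy-N-methylacetamide, CC(=O)N(C)OC
Why: Claisen acylation of a dianion; the more basic terminal carbanion of 11 adds to the Weinreb amide and the chelated adduct 12 holds until the acid quench, so neither double addition nor O-acylation is expected.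

Step 8
Reactants: 13 6-(2,4-dioxopentyl)-2,2-dimethyl-4H-1,3-dioxin-4-one; 7 ring B–ring A phenol
Product: 15 methyl 2-hydroxy-4-({2-methoxy-6-methyl-4-[(3,5,7-trioxooctanoyl)oxy]benzoyl}oxy)-6-methylbenzoate, via diketo acylketene 14 (not isolated)
Conditions: PhMe, 110 °C, 13 (1.2 equiv) added slowly to 7, acetone distilled off; evaporate and use crude
Reagents that add atoms: none
Why: retro-hetero-Diels–Alder loss of acetone gives acylketene 14, which the free ring B 4-OH of 7 should trap by addition to the ketene in preference to the hydrogen-bonded ring A 2-OH; no base is present, so the chain should stay open.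

Step 9
Reactants: 15 methyl 2-hydroxy-4-({2-methoxy-6-methyl-4-[(3,5,7-trioxooctanoyl)oxy]benzoyl}oxy)-6-methylbenzoate
Product: 17 methyl 4-({4-[(2,4-dihydroxy-6-methylbenzoyl)oxy]-2-methoxy-6-methylbenzoyl}oxy)-2-hydroxy-6-methylbenzoate (4-O-demethyl tridepside), via cyclic aldol 16 (not isolated)
Conditions: Et3N (2 equiv), CH2Cl2, −20 °C to rt; then TFA, rt
Reagents that add atoms: none
Why: Et3N forms the C2 enolate (C2–H lies between the aryl ester C1 and the C3 ketone), which adds to the C7 methyl-ketone carbonyl to make the C2–C7 bond (ring C C1–C6) and the cyclic aldol 16; E1cB loss of water and enolisation of the C3 and C5 ketones, completed by the acid, give the 2,4-dihydroxy-6-methylbenzoate ring. This is the aldol cyclisation–aromatisation known for 3,5,7-trioxoalkanoate esters made by acylketene trapping. The closure is 6-exo-trig at the C7 carbonyl, enolexo as seen from the ester enolate and enolendo as seen from the C3 ketone enolate, both allowed for a six-membered ring. No stereocentre remains, since the two sp3 centres of 16 vanish on aromatisation. The step needs the C-aldol at C7 to outrun O-attack of the C5 enol on C1 (pyranone) and Claisen attack of C6 on C1 (acylphloroglucinol), both of which would expel phenol 7; an amine base in an aprotic solvent at low temperature, without alkoxide or chelating metal ion, should favour the aldol, which the aryl ester helps by acidifying C2–H and which dehydration makes irreversible.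

Step 10
Reactants: 17 4-O-demethyl tridepside
Product: 18 methyl 2-hydroxy-4-({4-[(2-hydroxy-4-methoxy-6-methylbenzoyl)oxy]-2-methoxy-6-methylbenzoyl}oxy)-6-methylbenzoate (target)
Conditions: MeI (1.05 equiv), K2CO3 (1.1 equiv), acetone, rt
Reagents that add atoms: iodomethane, CI
Why: Williamson methylation with one equivalent of halide; only the ring C 4-OH is free and para to an ester carbonyl, the other two phenols are hydrogen-bonded to ortho ester carbonyls, and carbonate in acetone at rt should leave the aryl esters intact.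

**Compound list**

1 | methyl orsellinate (methyl 2,4-dihydroxy-6-methylbenzoate) | COC(=O)c1c(C)cc(O)cc1O | starting material
2 | methyl 4-(benzyloxy)-2-hydroxy-6-methylbenzoate | COC(=O)c1c(C)cc(OCc2ccccc2)cc1O | intermediate
3 | methyl 4-(benzyloxy)-2-methoxy-6-methylbenzoate | COC(=O)c1c(C)cc(OCc2ccccc2)cc1OC | intermediate
4 | 4-(benzyloxy)-2-methoxy-6-methylbenzoic acid | Cc1cc(OCc2ccccc2)cc(OC)c1C(=O)O | intermediate
5 | 4-(benzyloxy)-2-methoxy-6-methylbenzoic trifluoroacetic anhydride (not isolated) | Cc1cc(OCc2ccccc2)cc(OC)c1C(=O)OC(=O)C(F)(F)F | intermediate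
6 | methyl 4-{[4-(benzyloxy)-2-methoxy-6-methylbenzoyl]oxy}-2-hydroxy-6-methylbenzoate | COC(=O)c1c(C)cc(OC(=O)c2c(C)cc(OCc3ccccc3)cc2OC)cc1O | intermediate
7 | methyl 2-hydroxy-4-[(4-hydroxy-2-methoxy-6-methylbenzoyl)oxy]-6-methylbenzoate | COC(=O)c1c(C)cc(OC(=O)c2c(C)cc(O)cc2OC)cc1O | intermediate
8 | 2,2,6-trimethyl-4H-1,3-dioxin-4-one | CC1=CC(=O)OC(C)(C)O1 | starting material
9 | lithium dienolate of 8 (not isolated) | [Li+].C=C1C=C([O-])OC(C)(C)O1 | intermediate
10 | 2,2-dimethyl-6-(2-oxopropyl)-4H-1,3-dioxin-4-one | CC(=O)CC1=CC(=O)OC(C)(C)O1 | intermediate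
11 | dilithium dianion of 10 (not isolated) | [Li+].[Li+].C=C([O-])C=C1C=C([O-])OC(C)(C)O1 | intermediate
12 | dilithium tetrahedral adduct of 11 and N-methoxy-N-methylacetamide (not isolated) | [Li+].[Li+].CON(C)C(C)([O-])CC([O-])=CC1=CC(=O)OC(C)(C)O1 | intermediate
13 | 6-(2,4-dioxopentyl)-2,2-dimethyl-4H-1,3-dioxin-4-one | CC(=O)CC(=O)CC1=CC(=O)OC(C)(C)O1 | intermediate
14 | 3,5,7-trioxooct-1-en-1-one (diketo acylketene, not isolated) | CC(=O)CC(=O)CC(=O)C=C=O | intermediate
15 | methyl 2-hydroxy-4-({2-methoxy-6-methyl-4-[(3,5,7-trioxooctanoyl)oxy]benzoyl}oxy)-6-methylbenzoate | CC(=O)CC(=O)CC(=O)CC(=O)Oc1cc(C)c(C(=O)Oc2cc(C)c(C(=O)OC)c(O)c2)c(OC)c1 | intermediate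
16 | methyl 2-hydroxy-4-[(4-{[(2-hydroxy-2-methyl-4,6-dioxocyclohexyl)carbonyl]oxy}-2-methoxy-6-methylbenzoyl)oxy]-6-methylbenzoate (diastereomer mixture, not isolated) | CC1(O)CC(=O)CC(=O)C1C(=O)Oc1cc(C)c(C(=O)Oc2cc(C)c(C(=O)OC)c(O)c2)c(OC)c1 | intermediate
17 | methyl 4-({4-[(2,4-dihydroxy-6-methylbenzoyl)oxy]-2-methoxy-6-methylbenzoyl}oxy)-2-hydroxy-6-methylbenzoate | COC(=O)c1c(C)cc(OC(=O)c2c(C)cc(OC(=O)c3c(C)cc(O)cc3O)cc2OC)cc1O | intermediate
18 | methyl 2-hydroxy-4-({4-[(2-hydroxy-4-methoxy-6-methylbenzoyl)oxy]-2-methoxy-6-methylbenzoyl}oxy)-6-methylbenzoate | COC(=O)c1c(C)cc(OC(=O)c2c(C)cc(OC(=O)c3c(C)cc(OC)cc3O)cc2OC)cc1O | target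

**Step count**

Total steps: 10. Longest linear sequence: 8 steps (1, 2, 3, 4, 5, 8, 9, 10); the dioxinone branch (steps 6 and 7) joins at step 8.

**Steps most likely to fail**

Step 9 (key step). The aryloxy group is a good leaving group, so lactonisation through the C5 enol oxygen or Claisen attack of C6 on C1 may expel phenol 7 faster than the C2→C7 aldol closes. The fallback sets out from 13 and 7 and comes back at 18. The same aldol is run at the dioxinone stage, where the carboxyl oxygen is tied into the acetonide and nothing can be expelled: Et3N in CH2Cl2 should convert 13 into 7-hydroxy-2,2,5-trimethyl-4H-1,3-benzodioxin-4-one F1. Methylation (MeI, K2CO3, acetone) gives 7-methoxy-2,2,5-trimethyl-4H-1,3-benzodioxin-4-one F2. Opening with KOH in aqueous DMSO and cold acidification gives 2-hydroxy-4-methoxy-6-methylbenzoic acid F3. TFAA in toluene, through 2-hydroxy-4-methoxy-6-methylbenzoic trifluoroacetic anhydride F4, esterifies the free ring B 4-OH of 7 and gives 18 directly, so step 10 is not needed.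

Step 8. The acylketene may be consumed by attack of its own enol oxygen, or the aryl triketo ester may collapse thermally, before the weakly nucleophilic phenol has been acylated cleanly; partial acylation of the ring A hydroxyl is also possible. The fallback sets out from 1 and 7 and comes back at 17, using classical depside assembly without a ketene. Exhaustive benzylation of 1 (BnBr excess, K2CO3, DMF, 70 °C) gives methyl 2,4-bis(benzyloxy)-6-methylbenzoate F5. Saponification (KOH, aqueous DMSO, 90 °C) gives 2,4-bis(benzyloxy)-6-methylbenzoic acid F6. TFAA in toluene, through 2,4-bis(benzyloxy)-6-methylbenzoic trifluoroacetic anhydride F7, couples F6 with 7 to give methyl 4-({4-[(2,4-bis(benzyloxy)-6-methylbenzoyl)oxy]-2-methoxy-6-methylbenzoyl}oxy)-2-hydroxy-6-methylbenzoate F8. Hydrogenolysis (H2, Pd/C, EtOAc) then gives 17, and step 10 follows as planned.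

Step 7. The acidic diketone product may quench unreacted dianion by proton transfer, O-acylation may compete, and the sensitive diketo-dioxinone may be lost on purification. The fallback sets out from 10 and comes back at 13, replacing the Claisen acylation by aldol addition and oxidation. The dianion 11 (LDA, THF, −78 °C) adds to acetaldehyde, whose alkoxide product is not an acid, to give racemic 6-(4-hydroxy-2-oxopentyl)-2,2-dimethyl-4H-1,3-dioxin-4-one F9. Dess–Martin periodinane in CH2Cl2 then oxidises the secondary alcohol to give 13.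

**Further compounds**

F1 | step 9 | 7-hydroxy-2,2,5-trimethyl-4H-1,3-benzodioxin-4-one | CC1(C)OC(=O)c2c(C)cc(O)cc2O1
F2 | step 9 | 7-methoxy-2,2,5-trimethyl-4H-1,3-benzodioxin-4-one | CC1(C)OC(=O)c2c(C)cc(OC)cc2O1
F3 | step 9 | 2-hydroxy-4-methoxy-6-methylbenzoic acid (everninic acid) | Cc1cc(OC)cc(O)c1C(=O)O
F4 | step 9 | 2-hydroxy-4-methoxy-6-methylbenzoic trifluoroacetic anhydride | Cc1cc(OC)cc(O)c1C(=O)OC(=O)C(F)(F)F
F5 | step 8 | methyl 2,4-bis(benzyloxy)-6-methylbenzoate | COC(=O)c1c(C)cc(OCc2ccccc2)cc1OCc1ccccc1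
F6 | step 8 | 2,4-bis(benzyloxy)-6-methylbenzoic acid | Cc1cc(OCc2ccccc2)cc(OCc2ccccc2)c1C(=O)O
F7 | step 8 | 2,4-bis(benzyloxy)-6-methylbenzoic trifluoroacetic anhydride | Cc1cc(OCc2ccccc2)cc(OCc2ccccc2)c1C(=O)OC(=O)C(F)(F)F
F8 | step 8 | methyl 4-({4-[(2,4-bis(benzyloxy)-6-methylbenzoyl)oxy]-2-methoxy-6-methylbenzoyl}oxy)-2-hydroxy-6-methylbenzoate | COC(=O)c1c(C)cc(OC(=O)c2c(C)cc(OC(=O)c3c(C)cc(OCc4ccccc4)cc3OCc3ccccc3)cc2OC)cc1O
F9 | step 7 | 6-(4-hydroxy-2-oxopentyl)-2,2-dimethyl-4H-1,3-dioxin-4-one (racemic) | CC(O)CC(=O)CC1=CC(=O)OC(C)(C)O1
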